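Everything rests on disconnecting the C7–C8 bond (germacrane numbering) of the ten-membered carbocycle: C8 is a carbinol allylic to the butenolide C7=C11 double bond, the retron of an alkenylmetal–aldehyde addition. An intramolecular Nozaki–Hiyama–Kishi reaction of a C7 iodobutenolide with a C8 aldehyde should close the ten-membered ring, keep the tetrasubstituted alkene and set C8 under control of C6 in one operation. The precursor is a fully substituted β-iodobutenolide (C6 stereocentre, C13 acetate) carrying the C5–C1–C10–C9 chain, built from geranyl acetate, 3-bromobut-3-en-1-ol and methyl propiolate. The 4,5-epoxide is added last by peripheral attack on the macrocyclic E-alkene.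

Key step: step 14

Remark: germacrane numbering is used (C1 ketone, C4/C5 epoxide, C6 lactone carbinol, C7=C11 butenolide alkene, C8 tiglate carbinol, C10=C14 methylene, C12 lactone carbonyl, C13 acetoxymethyl). The temporary C1 carbinol made in step 4 is carried as both epimers (no descriptor in the SMILES) and is erased by oxidation in step 17.

Step 1
Reactants: 1 3-bromobut-3-en-1-ol
Product: 2 tert-butyl[(3-bromobut-3-en-1-yl)oxy]dimethylsilane
Conditions: TBSCl, imidazole, DMF, 0 °C to rt
Reagents that add atoms: tert-butyldimethylsilyl chloride, CC(C)(C)[Si](C)(C)Cl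
Why: Silyl ether formation on an unhindered primary alcohol; no stereocentre is involved.

Step 2
Reactants: 3 geranyl acetate
Product: 4 6,7-epoxygeranyl acetate (racemic epoxide)
Conditions: mCPBA (1.0 equiv), CH2Cl2, 0 °C
Reagents that add atoms: 3-chloroperbenzoic acid, OOC(=O)c1cccc(Cl)c1
Why: Prilezhaev epoxidation should select the distal trisubstituted alkene, because the other one is deactivated by the allylic acetate; the epoxide configuration is irrelevant since the ring is cleaved next.

Step 3
Reactants: 4 6,7-epoxygeranyl acetate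
Product: 6 (E)-6-acetoxy-4-methylhex-4-enal, via diol 5 (not isolated)
Conditions: H5IO6, THF/H2O, 0 °C to rt
Reagents that add atoms: water, O
Why: Acid-mediated epoxide hydrolysis to diol 5 followed by Malaprade glycol cleavage should give the aldehyde and acetone without touching the E-alkene.

Step 4
Reactants: 2 tert-butyl[(3-bromobut-3-en-1-yl)oxy]dimethylsilane; 6 (E)-6-acetoxy-4-methylhex-4-enal
Product: 8 (E)-9-(tert-butyldimethylsilyloxy)-6-hydroxy-3-methyl-7-methylidenenon-2-en-1-yl acetate, via alkenylmagnesium bromide 7 (not isolated)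
Conditions: Mg, THF, reflux (from 2); then 6, THF, −78 °C
Reagents that add atoms: none
Why: Grignard addition to the aldehyde forms the C1–C10 bond and should outrun attack on the acetate at −78 °C; the new C1 carbinol is formed as both epimers, which is harmless because it is oxidised in step 17.

Step 5
Reactants: 8 allylic alcohol
Product: 9 (E)-6,9-bis(tert-butyldimethylsilyloxy)-3-methyl-7-methylidenenon-2-en-1-yl acetate
Conditions: TBSCl, imidazole, DMF, rt
Reagents that add atoms: tert-butyldimethylsilyl chloride, CC(C)(C)[Si](C)(C)Cl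
Why: Silylation of the secondary allylic alcohol masks C1 for the organometallic steps; the acetate is inert.

Step 6
Reactants: 9 bis-silyl ether acetate
Product: 10 (E)-6,9-bis(tert-butyldimethylsilyloxy)-3-methyl-7-methylidenenon-2-en-1-ol
Conditions: K2CO3, MeOH, rt
Reagents that add atoms: none
Why: Base-catalysed transesterification (methanolysis) removes only the acetate, since silyl ethers are stable to K2CO3/MeOH.

Step 7
Reactants: 10 allylic alcohol
Product: 11 (E)-6,9-bis(tert-butyldimethylsilyloxy)-3-methyl-7-methylidenenon-2-enal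
Conditions: MnO2, CH2Cl2, rt
Reagents that add atoms: none
Why: MnO2 oxidation is selective for the allylic alcohol and should give the E-enal (C6 aldehyde) without isomerisation.

Step 8
Reactants: 11 enal; 12 methyl propiolate
Product: 14 methyl (4R,5E)-9,12-bis(tert-butyldimethylsilyloxy)-4-hydroxy-6-methyl-10-methylidenedodec-5-en-2-ynoate, via methylzinc acetylide 13 (not isolated)
Conditions: Me2Zn, (S,S)-ProPhenol (20 mol %), Ph3P=O (40 mol %), toluene, 4 °C
Reagents that add atoms: none
Why: Catalytic asymmetric alkynylation of an enal by a dinuclear zinc–ProPhenol complex forms the C6–C7 bond; the ligand enantiomer is the one that delivers the acetylide to the Si face (its antipode is used if the sense proves opposite), which sets 6R.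

Step 9
Reactants: 14 propargylic alcohol
Product: 15 methyl (4R,5E)-9,12-bis(tert-butyldimethylsilyloxy)-6-methyl-10-methylidene-4-(triethylsilyloxy)dodec-5-en-2-ynoate
Conditions: TESCl, imidazole, CH2Cl2, 0 °C
Reagents that add atoms: triethylsilyl chloride, CC[Si](CC)(CC)Cl
Why: Silylation gives an acid-labile C6 ether that keeps the hydroxyl from lactonising or quenching the cuprate in step 10; the stereocentre is untouched.

Step 10
Reactants: 15 silyloxy ynoate
Product: 17 methyl (2E,4R,5E)-2-(acetoxymethyl)-9,12-bis(tert-butyldimethylsilyloxy)-6-methyl-10-methylidene-4-(triethylsilyloxy)-3-(trimethylstannyl)dodeca-2,5-dienoate, via alkenylcopper 16 (not isolated)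
Conditions: Me3SnLi, CuBr·SMe2, THF, −78 °C; then BrCH2OAc, −78 to −30 °C
Reagents that add atoms: (trimethylstannyl)lithium (used as Me3SnCu·SMe2), [Li][Sn](C)(C)C; bromomethyl acetate, CC(=O)OCBr
Why: syn-Stannylcupration of the ynoate puts tin on C7 and copper on C11 on the same side, and C-alkylation of the alkenylcopper by the reactive α-acyloxy bromide with retention should place CH2OAc (C13) cis to tin and the ester cis to C6.

Step 11
Reactants: 17 alkenylstannane
Product: 18 methyl (2E,4R,5E)-2-(acetoxymethyl)-9,12-bis(tert-butyldimethylsilyloxy)-3-iodo-6-methyl-10-methylidene-4-(triethylsilyloxy)dodeca-2,5-dienoate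
Conditions: I2, CH2Cl2, 0 °C
Reagents that add atoms: iodine, II
Why: ipso-Iododestannylation replaces tin by iodine with retention of alkene geometry and is much faster than any reaction of iodine with the other alkenes.

Step 12
Reactants: 18 iodo enoate
Product: 20 [(5R)-5-[(1E)-5-(tert-butyldimethylsilyloxy)-8-hydroxy-2-methyl-6-methylideneoct-1-en-1-yl]-4-iodo-2-oxo-2,5-dihydrofuran-3-yl]methyl acetate, via hydroxy ester 19 (not isolated)
Conditions: CSA (0.2 equiv), MeOH/CH2Cl2 1:1, 0 °C to rt
Reagents that add atoms: none
Why: Acid-catalysed methanolysis should remove the triethylsilyl and the primary TBS ether while the hindered secondary TBS ether survives, and the freed C6 hydroxyl, cis to the ester, lactonises to the butenolide without touching C6.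

Step 13
Reactants: 20 iodobutenolide alcohol
Product: 21 [(5R)-5-[(1E)-5-(tert-butyldimethylsilyloxy)-2-methyl-6-methylidene-8-oxooct-1-en-1-yl]-4-iodo-2-oxo-2,5-dihydrofuran-3-yl]methyl acetate
Conditions: Dess–Martin periodinane, pyridine, CH2Cl2, 0 °C
Reagents that add atoms: none
Why: Buffered Dess–Martin oxidation gives the β,γ-unsaturated C8 aldehyde under conditions that should not move the C10=C14 double bond into conjugation; the aldehyde is used at once.

Step 14
Reactants: 21 iodobutenolide aldehyde
Product: 23 (6R,8S)-13-acetoxy-1-(tert-butyldimethylsilyloxy)-8-hydroxygermacra-4E,7(11),10(14)-trien-12,6-olide, via alkenylchromium dichloride 22 (not isolated)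
Conditions: CrCl2 (10 equiv), NiCl2 (1 mol %), degassed DMSO/THF 3:1, rt, syringe-pump addition of 21 to 2 mM
Reagents that add atoms: none
Why: Zerovalent nickel, formed from NiCl2 by divalent chromium, inserts into the C7–I bond, transmetalation gives the trivalent alkenylchromium 22, and this adds to the C8 aldehyde; aqueous work-up frees the alcohol. The closest known reaction type is the intramolecular Nozaki–Hiyama–Kishi coupling of alkenyl iodides and β-iodo enoates with aldehydes, which has closed ten-membered carbocycles. The step closes the ten-membered carbocycle in a 10-exo-trig addition to the carbonyl, leaving the butenolide fused at C6–C7. The new C8 stereocentre is controlled by C6: the C5–C1–C10–C9 bridge spans one face of the planar butenolide, so the aldehyde should add with its chromium-bound oxygen turned to the open face, giving 8S. The step needs chemoselectivity for the iodide and the aldehyde over lactone, acetate and silyl ether, which the coupling has by nature, and cyclisation over oligomerisation, which high dilution secures. Translactonisation to O8 is excluded because C8 lies trans to C12 across C7=C11.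

Step 15
Reactants: 23 macrocyclic alcohol
Product: 24 (6R,8S)-13-acetoxy-1-(tert-butyldimethylsilyloxy)-8-[(E)-2-methylbut-2-enoyloxy]germacra-4E,7(11),10(14)-trien-12,6-olide
Conditions: tigloyl chloride, pyridine, DMAP (cat.), CH2Cl2, 0 °C
Reagents that add atoms: (E)-2-methylbut-2-enoyl chloride, C/C=C(\C)C(=O)Cl
Why: DMAP-catalysed acylation of the secondary allylic alcohol proceeds with retention at C8 under weakly basic conditions that should not abstract the C6 hydrogen, and the E-tiglate cannot isomerise to a more stable form.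

Step 16
Reactants: 24 silyl ether tiglate
Product: 25 (6R,8S)-13-acetoxy-1-hydroxy-8-[(E)-2-methylbut-2-enoyloxy]germacra-4E,7(11),10(14)-trien-12,6-olide
Conditions: HF·pyridine, pyridine, THF, 0 °C to rt
Reagents that add atoms: none
Why: Fluoride-mediated desilylation under mildly acidic buffered conditions should leave both esters and the base-sensitive butenolide untouched.

Step 17
Reactants: 25 allylic alcohol
Product: 26 (6R,8S)-13-acetoxy-8-[(E)-2-methylbut-2-enoyloxy]-1-oxogermacra-4E,7(11),10(14)-trien-12,6-olide
Conditions: Dess–Martin periodinane, pyridine, CH2Cl2, 0 °C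
Reagents that add atoms: none
Why: Dess–Martin oxidation of the allylic alcohol gives the α-methylene ketone, and both C1 epimers converge on one compound.

Step 18
Reactants: 26 trienone
Product: 27 CNP0225286.1, (4R,5R,6S,8S)-13-acetoxy-4,5-epoxy-8-[(E)-2-methylbut-2-enoyloxy]-1-oxogermacra-7(11),10(14)-dien-12,6-olide
Conditions: mCPBA (1.1 equiv), CH2Cl2, 0 °C
Reagents that add atoms: 3-chloroperbenzoic acid, OOC(=O)c1cccc(Cl)c1
Why: Prilezhaev epoxidation should touch only C4=C5, the one alkene not conjugated to a carbonyl; with C6–H eclipsing the C4 methyl (1,3-allylic strain) the peracid attacks the outer face of the ring E-alkene, syn to the lactone oxygen, which sets 4R,5R as in related germacranolides.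

Compound list
1 | 3-bromobut-3-en-1-ol | C=C(Br)CCO | starting material
2 | tert-butyl[(3-bromobut-3-en-1-yl)oxy]dimethylsilane | C=C(Br)CCO[Si](C)(C)C(C)(C)C | intermediate
3 | geranyl acetate | CC(C)=CCC/C(C)=C/COC(C)=O | starting material
4 | 6,7-epoxygeranyl acetate (racemic) | CC1(C)OC1CC/C(C)=C/COC(C)=O | intermediate
5 | (E)-6,7-dihydroxy-3,7-dimethyloct-2-en-1-yl acetate (not isolated) | CC(C)(O)C(O)CC/C(C)=C/COC(C)=O | intermediate
6 | (E)-6-acetoxy-4-methylhex-4-enal | O=CCC/C(C)=C/COC(C)=O | intermediate
7 | [4-(tert-butyldimethylsilyloxy)but-1-en-2-yl]magnesium bromide (not isolated) | C=C([Mg]Br)CCO[Si](C)(C)C(C)(C)C | intermediate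
8 | (E)-9-(tert-butyldimethylsilyloxy)-6-hydroxy-3-methyl-7-methylidenenon-2-en-1-yl acetate (C1 epimers) | CC(=O)OC/C=C(\C)CCC(O)C(=C)CCO[Si](C)(C)C(C)(C)C | intermediate
9 | (E)-6,9-bis(tert-butyldimethylsilyloxy)-3-methyl-7-methylidenenon-2-en-1-yl acetate | CC(=O)OC/C=C(\C)CCC(O[Si](C)(C)C(C)(C)C)C(=C)CCO[Si](C)(C)C(C)(C)C | intermediate
10 | (E)-6,9-bis(tert-butyldimethylsilyloxy)-3-methyl-7-methylidenenon-2-en-1-ol | OC/C=C(\C)CCC(O[Si](C)(C)C(C)(C)C)C(=C)CCO[Si](C)(C)C(C)(C)C | intermediate
11 | (E)-6,9-bis(tert-butyldimethylsilyloxy)-3-methyl-7-methylidenenon-2-enal | O=C/C=C(\C)CCC(O[Si](C)(C)C(C)(C)C)C(=C)CCO[Si](C)(C)C(C)(C)C | intermediate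
12 | methyl propiolate | C#CC(=O)OC | starting material
13 | methyl 3-(methylzincio)propiolate (not isolated) | C[Zn]C#CC(=O)OC | intermediate
14 | methyl (4R,5E)-9,12-bis(tert-butyldimethylsilyloxy)-4-hydroxy-6-methyl-10-methylidenedodec-5-en-2-ynoate | COC(=O)C#C[C@H](O)/C=C(\C)CCC(O[Si](C)(C)C(C)(C)C)C(=C)CCO[Si](C)(C)C(C)(C)C | intermediate
15 | 4-O-triethylsilyl ether of 14 | COC(=O)C#C[C@H](O[Si](CC)(CC)CC)/C=C(\C)CCC(O[Si](C)(C)C(C)(C)C)C(=C)CCO[Si](C)(C)C(C)(C)C | intermediate
16 | 2-cuprio-3-(trimethylstannyl) enoate from 15, tin and copper cis (not isolated) | COC(=O)/C([Cu])=C(\[C@H](O[Si](CC)(CC)CC)/C=C(\C)CCC(O[Si](C)(C)C(C)(C)C)C(=C)CCO[Si](C)(C)C(C)(C)C)[Sn](C)(C)C | intermediate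
17 | methyl (2E,4R,5E)-2-(acetoxymethyl)-9,12-bis(tert-butyldimethylsilyloxy)-6-methyl-10-methylidene-4-(triethylsilyloxy)-3-(trimethylstannyl)dodeca-2,5-dienoate | COC(=O)/C(COC(C)=O)=C(\[C@H](O[Si](CC)(CC)CC)/C=C(\C)CCC(O[Si](C)(C)C(C)(C)C)C(=C)CCO[Si](C)(C)C(C)(C)C)[Sn](C)(C)C | intermediate
18 | 3-iodo analogue of 17 | COC(=O)/C(COC(C)=O)=C(\[C@H](O[Si](CC)(CC)CC)/C=C(\C)CCC(O[Si](C)(C)C(C)(C)C)C(=C)CCO[Si](C)(C)C(C)(C)C)I | intermediate
19 | methyl (2E,4R,5E)-2-(acetoxymethyl)-9-(tert-butyldimethylsilyloxy)-4,12-dihydroxy-3-iodo-6-methyl-10-methylidenedodeca-2,5-dienoate (not isolated) | COC(=O)/C(COC(C)=O)=C(\[C@H](O)/C=C(\C)CCC(O[Si](C)(C)C(C)(C)C)C(=C)CCO)I | intermediate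
20 | [(5R)-5-[(1E)-5-(tert-butyldimethylsilyloxy)-8-hydroxy-2-methyl-6-methylideneoct-1-en-1-yl]-4-iodo-2-oxo-2,5-dihydrofuran-3-yl]methyl acetate | O=C1O[C@H](/C=C(\C)CCC(O[Si](C)(C)C(C)(C)C)C(=C)CCO)C(I)=C1COC(C)=O | intermediate
21 | 8-oxo (aldehyde) analogue of 20 | O=C1O[C@H](/C=C(\C)CCC(O[Si](C)(C)C(C)(C)C)C(=C)CC=O)C(I)=C1COC(C)=O | intermediate
22 | alkenylchromium dichloride from 21, chromium in place of iodine (not isolated) | O=C1O[C@H](/C=C(\C)CCC(O[Si](C)(C)C(C)(C)C)C(=C)CC=O)C([Cr](Cl)Cl)=C1COC(C)=O | intermediate
23 | (6R,8S)-13-acetoxy-1-(tert-butyldimethylsilyloxy)-8-hydroxygermacra-4E,7(11),10(14)-trien-12,6-olide | C=C1C[C@H](O)C2=C(COC(C)=O)C(=O)O[C@@H]2/C=C(\C)CCC1O[Si](C)(C)C(C)(C)C | intermediate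
24 | 8-O-tiglate of 23 | C=C1C[C@H](OC(=O)/C(C)=C/C)C2=C(COC(C)=O)C(=O)O[C@@H]2/C=C(\C)CCC1O[Si](C)(C)C(C)(C)C | intermediate
25 | 1-hydroxy compound from 24 | C=C1C[C@H](OC(=O)/C(C)=C/C)C2=C(COC(C)=O)C(=O)O[C@@H]2/C=C(\C)CCC1O | intermediate
26 | (6R,8S)-13-acetoxy-8-tigloyloxy-1-oxogermacra-4E,7(11),10(14)-trien-12,6-olide | C=C1C[C@H](OC(=O)/C(C)=C/C)C2=C(COC(C)=O)C(=O)O[C@@H]2/C=C(\C)CCC1=O | intermediate
27 | CNP0225286.1 | C=C1C[C@H](OC(=O)/C(C)=C/C)C2=C(COC(C)=O)C(=O)O[C@@H]2[C@H]2O[C@]2(C)CCC1=O | target

Total step count: 18. Longest linear sequence: 17 steps (steps 2 to 18, from geranyl acetate).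

Steps most likely to fail

Step 14. The ring closure may suffer from intermolecular coupling or reduction of the carbon–iodine bond, and the aldehyde may be attacked from the other face, so that the C8 epimer dominates. The fallback for the stereochemical failure sets out from 21: the cyclisation then delivers the 8R alcohol F1, and this is esterified with tiglic acid under Mitsunobu conditions (PPh3, DIAD, THF, 0 °C). The Mitsunobu reaction inverts C8 and gives 24 directly, where the route is rejoined; substitution with allylic shift is unlikely because it would have to occur at the fully substituted C11.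

Step 10. The alkylation of the alkenylcopper may be outrun by protonation or by attack at the acetate carbonyl, so that C13 is not introduced. The fallback sets out from 15 and uses the same stannylcupration, but the alkenylcopper is transmetalated with ZnCl2 and trapped with monomeric formaldehyde in an aldol-type hydroxymethylation. This gives the hydroxymethyl stannane F2, which is acetylated (Ac2O, pyridine, DMAP) and returns to the route at 17.

Step 18. The peracid may attack the wrong face of the ring alkene if the macrocycle adopts another conformation, or selectivity between alkenes may be lost. The fallback sets out from 26 and replaces substrate control by reagent control: a Shi epoxidation with the D-fructose-derived ketone and Oxone in buffered MeCN/dimethoxymethane–water at 0 °C, whose spiro transition state should give the 4R,5R epoxide of an E-trisubstituted alkene irrespective of ring conformation. It returns to the route at 27 and makes no new compound (F0).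

Further compounds
F1 | step 14 | (6R,8R)-13-acetoxy-1-(tert-butyldimethylsilyloxy)-8-hydroxygermacra-4E,7(11),10(14)-trien-12,6-olide (C8 epimer of 23) | C=C1C[C@@H](O)C2=C(COC(C)=O)C(=O)O[C@@H]2/C=C(\C)CCC1O[Si](C)(C)C(C)(C)C
F2 | step 10 | methyl (2E,4R,5E)-9,12-bis(tert-butyldimethylsilyloxy)-2-(hydroxymethyl)-6-methyl-10-methylidene-4-(triethylsilyloxy)-3-(trimethylstannyl)dodeca-2,5-dienoate | COC(=O)/C(CO)=C(\[C@H](O[Si](CC)(CC)CC)/C=C(\C)CCC(O[Si](C)(C)C(C)(C)C)C(=C)CCO[Si](C)(C)C(C)(C)C)[Sn](C)(C)C
F0 | step 18 | none | none
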